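**Retrosynthetic overview**

- Cadinane numbering: ring A = C1–C6 (C4=C5, C3–OAc), ring B = C1/C6–C10 (C7 acrylic acid, C8 ester, C10 methyl carbinol). Late events on a cis-octalin: Yamaguchi esterification of 8-OH with the acetonide-protected side-chain acid, C12 aldehyde → C11 methylenation → chlorite oxidation, and HAT hydration of a 10(14)-methylene.
- Key disconnection: C1–C6 and C8–C9 are cut together, which unravels both rings to an acyclic (2Z,4Z)-dienal C8(=O)–C7=C6–C5=C4–C3–C2–C1=C10(CH3)2, an isomer of the bicyclic carbinol.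
- Enabling feature: C6 is allylic to the ring A olefin C4=C5 and β to the carbinol carbon C8, so C6=C7–C8=O can be an enal. The methyl carbinol C10 with its neighbours C1 and C9 and its methyl C14 is a former isopropylidene group that can act twice as ene donor. Ring B is thus a 3+3 sum of enal and isopropylidene.
- Ring order: temporary 2H-pyran (O–C4 bond, absent from the target, stores the Z geometry of C6=C7) → opened by the Lewis acid in the key step → ring A (C1–C6) → ring B (C8–C9).
- The dienal is built by three stereodefining steps: zinc-catalysed alkynylation (C3), cuprate syn-addition ((Z)-C4=C5), Still–Gennari olefination ((Z)-C6=C7).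

Key step: step 12

Remark on naming: cadinane numbering is used for all bicyclic compounds; β is the face of ring B that carries H-1 and H-6 in the target, α the opposite face (target: 3β-OAc, 7β-H, 8α-O-acyl, 10β-OH, 10α-CH3).
Assumption: in step 2 the ProPhenol antipode is the one that gives the 4S alcohol; (R,R)-ProPhenol is assumed from the usual sense of induction.

**Route**

Step 1
Reactants: 1 4-methylpent-3-en-1-ol
Product: 2 4-methylpent-3-enal
Conditions: Dess–Martin periodinane, NaHCO3, CH2Cl2, 0 °C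
Reagents that add atoms: none
Why: Buffered Dess–Martin oxidation should give the β,γ-unsaturated aldehyde without migration of the double bond; no stereocenter is involved.

Step 2
Reactants: 2 4-methylpent-3-enal; 3 methyl propiolate
Product: 4 methyl (4S)-4-hydroxy-7-methyloct-6-en-2-ynoate
Conditions: Me2Zn, (R,R)-ProPhenol (20 mol %), Ph3P=O (40 mol %), toluene, 0 °C; aq. NH4Cl
Reagents that add atoms: none
Why: Zinc–ProPhenol catalysed enantioselective alkynylation of an aldehyde, in which the dinuclear zinc catalyst delivers the alkynyl group to one aldehyde face and sets C3 (4S in this compound).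

Step 3
Reactants: 4 methyl (4S)-4-hydroxy-7-methyloct-6-en-2-ynoate
Product: 5 methyl (4S)-4-(tert-butyldimethylsilyloxy)-7-methyloct-6-en-2-ynoate
Conditions: TBSCl, imidazole, DMF, rt
Reagents that add atoms: tert-butyldimethylsilyl chloride, CC(C)(C)[Si](C)(C)Cl
Why: Standard silylation of a secondary alcohol; the silyl ether also prevents lactonisation after the next step.

Step 4
Reactants: 5 methyl (4S)-4-(tert-butyldimethylsilyloxy)-7-methyloct-6-en-2-ynoate
Product: 6 methyl (2Z,4S)-4-(tert-butyldimethylsilyloxy)-3,7-dimethylocta-2,6-dienoate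
Conditions: Me2CuLi (from MeLi, CuI), THF, −78 °C; MeOH, −78 °C
Reagents that add atoms: lithium dimethylcuprate, [Li+].C[Cu-]C
Why: Cuprate conjugate addition to an ynoate is a syn-carbocupration, and protonation at −78 °C with retention should give the Z enoate (ester cis to the carbinol carbon, the future cis relation of C6 and C3).

Step 5
Reactants: 6 methyl (2Z,4S)-4-(tert-butyldimethylsilyloxy)-3,7-dimethylocta-2,6-dienoate
Product: 7 (2Z,4S)-4-(tert-butyldimethylsilyloxy)-3,7-dimethylocta-2,6-dien-1-ol
Conditions: i-Bu2AlH (2.2 equiv), CH2Cl2, −78 °C; aq. potassium sodium tartrate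
Reagents that add atoms: none
Why: 1,2-Reduction of an enoate by an aluminium hydride leaves the olefin geometry and the silyl ether untouched.

Step 6
Reactants: 7 (2Z,4S)-4-(tert-butyldimethylsilyloxy)-3,7-dimethylocta-2,6-dien-1-ol
Product: 8 (2Z,4S)-4-(tert-butyldimethylsilyloxy)-3,7-dimethylocta-2,6-dienal
Conditions: MnO2, CH2Cl2, rt
Reagents that add atoms: none
Why: Neutral allylic oxidation with MnO2 should keep the Z geometry of this neral-type enal.

Step 7
Reactants: 9 2-iodoethanol
Product: 10 triethyl(2-iodoethoxy)silane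
Conditions: TESCl, imidazole, CH2Cl2, 0 °C
Reagents that add atoms: chlorotriethylsilane, CC[Si](Cl)(CC)CC
Why: Standard silylation; the primary triethylsilyl ether is chosen because it can later be oxidised directly to the aldehyde.

Step 8
Reactants: 11 methyl bis(2,2,2-trifluoroethyl)phosphonoacetate; 10 triethyl(2-iodoethoxy)silane
Product: 12 methyl 2-[bis(2,2,2-trifluoroethoxy)phosphoryl]-4-(triethylsilyloxy)butanoate (racemic)
Conditions: NaH, DMF, 0 °C to rt
Reagents that add atoms: none
Why: C-Alkylation of the stabilised phosphonoacetate anion with a primary iodide; the new stereocenter is lost in the olefination.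

Step 9
Reactants: 8 (2Z,4S)-4-(tert-butyldimethylsilyloxy)-3,7-dimethylocta-2,6-dienal; 12 methyl 2-[bis(2,2,2-trifluoroethoxy)phosphoryl]-4-(triethylsilyloxy)butanoate
Product: 13 methyl (2Z,4Z,6S)-6-(tert-butyldimethylsilyloxy)-5,9-dimethyl-2-[2-(triethylsilyloxy)ethyl]deca-2,4,8-trienoate
Conditions: KN(SiMe3)2, 18-crown-6, THF, −78 °C
Reagents that add atoms: none
Why: Still–Gennari olefination with a trifluoroethyl phosphonate and a dissociated potassium counter-ion is kinetically Z-selective, placing the ester carbon (future C8) cis to C5.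

Step 10
Reactants: 13 methyl (2Z,4Z,6S)-6-(tert-butyldimethylsilyloxy)-5,9-dimethyl-2-[2-(triethylsilyloxy)ethyl]deca-2,4,8-trienoate
Product: 14 (2Z,4Z,6S)-6-(tert-butyldimethylsilyloxy)-5,9-dimethyl-2-[2-(triethylsilyloxy)ethyl]deca-2,4,8-trien-1-ol
Conditions: i-Bu2AlH (2.2 equiv), CH2Cl2, −78 °C; aq. potassium sodium tartrate
Reagents that add atoms: none
Why: 1,2-Reduction of the dienoate to the dienyl alcohol with both Z olefins and both silyl ethers retained.

Step 11
Reactants: 14 (2Z,4Z,6S)-6-(tert-butyldimethylsilyloxy)-5,9-dimethyl-2-[2-(triethylsilyloxy)ethyl]deca-2,4,8-trien-1-ol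
Product: 16 2-methyl-2-[(1S)-1-(tert-butyldimethylsilyloxy)-4-methylpent-3-enyl]-5-[2-(triethylsilyloxy)ethyl]-2H-pyran (both C2 epimers), via free dienal 15 (not isolated)
Conditions: MnO2, CH2Cl2, rt
Reagents that add atoms: none
Why: Allylic oxidation gives the free (2Z,4Z)-dienal 15, which should close by thermal oxa-6π electrocyclisation to the 2H-pyran valence tautomer (favoured by the fully substituted δ-carbon); the new pyran stereocenter is erased when the ring is opened in the next step.

Step 12
Reactants: 16 2-methyl-2-[(1S)-1-(tert-butyldimethylsilyloxy)-4-methylpent-3-enyl]-5-[2-(triethylsilyloxy)ethyl]-2H-pyran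
Product: 19 cis-fused carbinol (3β-OTBS; 7α-CH2CH2OTES; 8α-OH; 10(14)-methylene; 1β-H 6β-H 7β-H), via Me2AlCl-bound dienal 17 (not isolated), via Me2AlCl-bound ene aldehyde 18 (not isolated)
Conditions: Me2AlCl (2.5 equiv), CH2Cl2, −78 to −20 °C; aq. potassium sodium tartrate
Reagents that add atoms: none
Why: Me2AlCl binds the ring oxygen of pyran 16 and opens the ring (Lewis acid-assisted retro-oxa-6π opening) directly to the oxygen-bound aluminium complex 17 of the (2Z,4Z)-dienal, so the free aldehyde is not formed; in 17 the C1=C10 olefin adds through C1 to the β-carbon C6 (6-exo-trig closure of ring A) while a methyl hydrogen of the developing C10 cation passes suprafacially to C7, an intramolecular ene reaction with C6=C7 as enophile that gives the aluminium-bound aldehyde 18 with a new isopropenyl group; the complexed aldehyde then closes ring B by a type 2 carbonyl-ene reaction (C9 to C8, hydrogen from C14 to oxygen; carbonyl exocyclic and C10 of the ene olefin endocyclic to the forming six-membered ring), and the tartrate work-up releases carbinol 19 from aluminium, so the whole step is an isomerisation of 16. The closest known reaction type is the sequential ene annulation of enals with alkenes under alkylaluminium chlorides (conjugate ene reaction followed by type 2 carbonyl-ene cyclisation). C1 and C6 are controlled by C3: ring A should form through a half-chair with the C3 silyloxy group pseudoaxial (A(1,2) strain with the C4 methyl), the attacking olefin equatorial at C1 and the fully substituted enal carbon C7 pseudoaxial at C6 (A(1,3) strain with H-5 in the twisted dienal), which gives the cis ring fusion anti to the C3 oxygen. C7 is controlled by the Z geometry of C6=C7 that the pyran ring stores: suprafacial delivery of C1 and H across a double bond in which C8 is cis to C5 places the C7 side chain cis to C5. C8 should be set in a chair with the C7 side chain equatorial and the aluminium-bound carbonyl axial, as the six-centre hydrogen transfer from C14 requires, giving the 8α-carbinol. The step needs the ene pathway to win over collapse of the zwitterion to a dihydropyran or cyclobutane and over E/Z leakage at C6=C7: both collapses are reversible under Me2AlCl while the hydrogen shift is not, Me2AlCl scavenges protons as methane, and the Z-configured complex 17 is regenerated from the pyran.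

Step 13
Reactants: 19 cis-fused carbinol (3β-OTBS; 7α-CH2CH2OTES; 8α-OH; 10(14)-methylene)
Product: 21 8α,10β-diol (10α-CH3; 3β-OTBS; 12-OTES), via hydroperoxide 20 (not isolated)
Conditions: Co(acac)2 (20 mol %), PhSiH3, O2 (1 atm), i-PrOH/THF, rt; then PPh3
Reagents that add atoms: dioxygen, O=O
Why: Mukaiyama hydration (cobalt hydride HAT) is Markovnikov and prefers the 1,1-disubstituted over the trisubstituted olefin, and the C10 radical should be trapped by O2 from the convex β-face because the α-face is closed by C2, C5, the C7 side chain and O-8.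

Step 14
Reactants: 22 but-2-yne-1,4-diol
Product: 23 (E)-2-(tributylstannyl)but-2-ene-1,4-diol
Conditions: Bu3SnH, Pd(PPh3)2Cl2 (2 mol %), THF, rt
Reagents that add atoms: tributyltin hydride, CCCC[SnH](CCCC)CCCC
Why: Palladium-catalysed hydrostannation is a syn addition, so the two hydroxymethyl groups end up cis, as the side chain requires.

Step 15
Reactants: 23 (E)-2-(tributylstannyl)but-2-ene-1,4-diol
Product: 24 tributyl(2,2-dimethyl-4,7-dihydro-1,3-dioxepin-5-yl)stannane
Conditions: 2,2-dimethoxypropane, PPTS (cat.), CH2Cl2, rt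
Reagents that add atoms: 2,2-dimethoxypropane, COC(C)(C)OC
Why: Acetonide formation from a cis-1,4-diol; the seven-membered ring also locks the olefin geometry for all later steps.

Step 16
Reactants: 24 tributyl(2,2-dimethyl-4,7-dihydro-1,3-dioxepin-5-yl)stannane
Product: 26 2,2-dimethyl-4,7-dihydro-1,3-dioxepine-5-carboxylic acid, via vinyllithium 25 (not isolated)
Conditions: n-BuLi, THF, −78 °C; CO2; aq. NaH2PO4
Reagents that add atoms: carbon dioxide, O=C=O
Why: Tin–lithium exchange of an alkenylstannane followed by carboxylation, with the ring-locked geometry retained.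

Step 17
Reactants: 21 8α,10β-diol (3β-OTBS; 12-OTES); 26 2,2-dimethyl-4,7-dihydro-1,3-dioxepine-5-carboxylic acid
Product: 28 8α-(2,2-dimethyl-4,7-dihydro-1,3-dioxepine-5-carbonyloxy) 10β-ol (3β-OTBS; 12-OTES), via mixed anhydride 27 (not isolated)
Conditions: 2,4,6-trichlorobenzoyl chloride, Et3N, THF, rt; then 21, DMAP, toluene, rt
Reagents that add atoms: none
Why: Yamaguchi esterification acylates the secondary 8-OH with retention and leaves the tertiary 10-OH alone; the ring-locked olefin of the acid cannot isomerise.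

Step 18
Reactants: 28 8α-ester (3β-OTBS; 12-OTES; 10β-OH)
Product: 29 12-aldehyde (7α-CH2CHO; 3β-OTBS; 8α-ester; 10β-OH)
Conditions: (COCl)2, DMSO, CH2Cl2, −78 to −30 °C; Et3N, to 0 °C
Reagents that add atoms: none
Why: Under Swern conditions a primary triethylsilyl ether is cleaved and oxidised to the aldehyde in one pot, while the secondary TBS ether, the acetonide and the tertiary alcohol should survive.

Step 19
Reactants: 29 12-aldehyde (3β-OTBS; 8α-ester; 10β-OH)
Product: 31 11(13)-en-12-al (α-methylene aldehyde; 3β-OTBS; 8α-ester; 10β-OH), via Mannich base 30 (not isolated)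
Conditions: Eschenmoser's salt, Et3N, CH2Cl2, rt
Reagents that add atoms: N,N-dimethylmethyleneiminium iodide, C=[N+](C)C.[I-]
Why: Mannich reaction at C11 followed by β-elimination of dimethylamine gives the α-methylene aldehyde; C7 is not α to the carbonyl and should not epimerise.

Step 20
Reactants: 31 11(13)-en-12-al (3β-OTBS; 8α-ester; 10β-OH)
Product: 32 11(13)-en-12-oic acid (3β-OTBS; 8α-ester; 10β-OH)
Conditions: NaClO2, NaH2PO4, 2-methyl-2-butene, t-BuOH/H2O, rt
Reagents that add atoms: sodium chlorite, [Na+].[O-]Cl=O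
Why: Pinnick oxidation converts the enal into the acrylic acid without touching the olefins, since hypochlorite is scavenged.

Step 21
Reactants: 32 11(13)-en-12-oic acid (3β-OTBS)
Product: 33 3β-hydroxy acid (8α-ester; 10β-OH; acetonide intact)
Conditions: Bu4NF, AcOH, THF, rt
Reagents that add atoms: none
Why: Buffered fluoride cleaves the secondary silyl ether and leaves the esters and the acetonide intact.

Step 22
Reactants: 33 3β-hydroxy acid
Product: 34 3β-acetoxy acid (8α-ester; 10β-OH; acetonide intact)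
Conditions: Ac2O, pyridine, CH2Cl2, rt; then H2O
Reagents that add atoms: acetic anhydride, CC(=O)OC(C)=O
Why: Acetylation without DMAP should be selective for the secondary allylic alcohol over the tertiary 10-OH, and any mixed anhydride at C12 is hydrolysed on aqueous work-up.

Step 23
Reactants: 34 3β-acetoxy acid (acetonide)
Product: 35 target (CNP0468194.4)
Conditions: AcOH/H2O/THF (3:1:1), rt
Reagents that add atoms: none
Why: Mild acid hydrolysis of the labile seven-membered acetonide frees the two primary hydroxyls; the allylic acetate, the esters and the tertiary alcohol should tolerate these conditions.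

**Compound list**

1 | 4-methylpent-3-en-1-ol | CC(C)=CCCO | starting material
2 | 4-methylpent-3-enal | CC(C)=CCC=O | intermediate
3 | methyl propiolate | C#CC(=O)OC | starting material
4 | methyl (4S)-4-hydroxy-7-methyloct-6-en-2-ynoate | COC(=O)C#C[C@@H](O)CC=C(C)C | intermediate
5 | methyl (4S)-4-(tert-butyldimethylsilyloxy)-7-methyloct-6-en-2-ynoate | COC(=O)C#C[C@@H](O[Si](C)(C)C(C)(C)C)CC=C(C)C | intermediate
6 | methyl (2Z,4S)-4-(tert-butyldimethylsilyloxy)-3,7-dimethylocta-2,6-dienoate | COC(=O)\C=C(C)/[C@@H](O[Si](C)(C)C(C)(C)C)CC=C(C)C | intermediate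
7 | (2Z,4S)-4-(tert-butyldimethylsilyloxy)-3,7-dimethylocta-2,6-dien-1-ol | OC\C=C(C)/[C@@H](O[Si](C)(C)C(C)(C)C)CC=C(C)C | intermediate
8 | (2Z,4S)-4-(tert-butyldimethylsilyloxy)-3,7-dimethylocta-2,6-dienal | O=C\C=C(C)/[C@@H](O[Si](C)(C)C(C)(C)C)CC=C(C)C | intermediate
9 | 2-iodoethanol | OCCI | starting material
10 | triethyl(2-iodoethoxy)silane | CC[Si](CC)(CC)OCCI | intermediate
11 | methyl bis(2,2,2-trifluoroethyl)phosphonoacetate | COC(=O)CP(=O)(OCC(F)(F)F)OCC(F)(F)F | starting material
12 | methyl 2-[bis(2,2,2-trifluoroethoxy)phosphoryl]-4-(triethylsilyloxy)butanoate (racemic) | COC(=O)C(CCO[Si](CC)(CC)CC)P(=O)(OCC(F)(F)F)OCC(F)(F)F | intermediate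
13 | methyl (2Z,4Z,6S)-6-(tert-butyldimethylsilyloxy)-5,9-dimethyl-2-[2-(triethylsilyloxy)ethyl]deca-2,4,8-trienoate | COC(=O)/C(CCO[Si](CC)(CC)CC)=C\C=C(C)/[C@@H](O[Si](C)(C)C(C)(C)C)CC=C(C)C | intermediate
14 | (2Z,4Z,6S)-6-(tert-butyldimethylsilyloxy)-5,9-dimethyl-2-[2-(triethylsilyloxy)ethyl]deca-2,4,8-trien-1-ol | OC/C(CCO[Si](CC)(CC)CC)=C\C=C(C)/[C@@H](O[Si](C)(C)C(C)(C)C)CC=C(C)C | intermediate
15 | (2Z,4Z,6S)-6-(tert-butyldimethylsilyloxy)-5,9-dimethyl-2-[2-(triethylsilyloxy)ethyl]deca-2,4,8-trienal (free dienal) | O=C/C(CCO[Si](CC)(CC)CC)=C\C=C(C)/[C@@H](O[Si](C)(C)C(C)(C)C)CC=C(C)C | intermediate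
16 | 2-methyl-2-[(1S)-1-(tert-butyldimethylsilyloxy)-4-methylpent-3-enyl]-5-[2-(triethylsilyloxy)ethyl]-2H-pyran (both C2 epimers) | CC1(OC=C(CCO[Si](CC)(CC)CC)C=C1)[C@@H](O[Si](C)(C)C(C)(C)C)CC=C(C)C | intermediate
17 | Me2AlCl complex of the (2Z,4Z)-dienal: chlorodimethylaluminium bound to the carbonyl oxygen of the ring-opened pyran | C[Al-](C)(Cl)[O+]=C/C(CCO[Si](CC)(CC)CC)=C\C=C(C)/[C@@H](O[Si](C)(C)C(C)(C)C)CC=C(C)C | intermediate
18 | Me2AlCl complex of the ene aldehyde: ring A closed, C1 isopropenyl and C6 side chain cis and both trans to 3-OTBS, C6 bears CH(CHO)CH2CH2OTES with C7 as in 19, aluminium on the carbonyl oxygen | C[Al-](C)(Cl)[O+]=C[C@H](CCO[Si](CC)(CC)CC)[C@@H]1C=C(C)[C@@H](O[Si](C)(C)C(C)(C)C)C[C@@H]1C(C)=C | intermediate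
19 | cis-fused carbinol: 3β-OTBS, 7α-CH2CH2OTES, 8α-OH, 10(14)-methylene, 1β-H, 6β-H, 7β-H | CC[Si](CC)(CC)OCC[C@@H]1[C@@H]2C=C(C)[C@@H](O[Si](C)(C)C(C)(C)C)C[C@@H]2C(=C)C[C@@H]1O | intermediate
20 | 10β-hydroperoxide of 19 (10α-CH3) | CC[Si](CC)(CC)OCC[C@@H]1[C@@H]2C=C(C)[C@@H](O[Si](C)(C)C(C)(C)C)C[C@@H]2[C@@](C)(OO)C[C@@H]1O | intermediate
21 | 8α,10β-diol (10α-CH3, 3β-OTBS, 12-OTES) | CC[Si](CC)(CC)OCC[C@@H]1[C@@H]2C=C(C)[C@@H](O[Si](C)(C)C(C)(C)C)C[C@@H]2[C@@](C)(O)C[C@@H]1O | intermediate
22 | but-2-yne-1,4-diol | OCC#CCO | starting material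
23 | (E)-2-(tributylstannyl)but-2-ene-1,4-diol | OC/C=C(\CO)[Sn](CCCC)(CCCC)CCCC | intermediate
24 | tributyl(2,2-dimethyl-4,7-dihydro-1,3-dioxepin-5-yl)stannane | CC1(C)OCC=C(CO1)[Sn](CCCC)(CCCC)CCCC | intermediate
25 | (2,2-dimethyl-4,7-dihydro-1,3-dioxepin-5-yl)lithium | CC1(C)OCC=C(CO1)[Li] | intermediate
26 | 2,2-dimethyl-4,7-dihydro-1,3-dioxepine-5-carboxylic acid | CC1(C)OCC=C(CO1)C(=O)O | intermediate
27 | mixed anhydride of 26 with 2,4,6-trichlorobenzoic acid | CC1(C)OCC=C(CO1)C(=O)OC(=O)c1c(Cl)cc(Cl)cc1Cl | intermediate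
28 | 8α-ester of 21 with acid 26 (3β-OTBS, 12-OTES, 10β-OH) | CC[Si](CC)(CC)OCC[C@@H]1[C@@H]2C=C(C)[C@@H](O[Si](C)(C)C(C)(C)C)C[C@@H]2[C@@](C)(O)C[C@@H]1OC(=O)C1=CCOC(C)(C)OC1 | intermediate
29 | 12-aldehyde (7α-CH2CHO, 3β-OTBS, 8α-ester, 10β-OH) | O=CC[C@@H]1[C@@H]2C=C(C)[C@@H](O[Si](C)(C)C(C)(C)C)C[C@@H]2[C@@](C)(O)C[C@@H]1OC(=O)C1=CCOC(C)(C)OC1 | intermediate
30 | Mannich base: 11-(dimethylaminomethyl) 12-aldehyde (C11 epimers) | O=CC(CN(C)C)[C@@H]1[C@@H]2C=C(C)[C@@H](O[Si](C)(C)C(C)(C)C)C[C@@H]2[C@@](C)(O)C[C@@H]1OC(=O)C1=CCOC(C)(C)OC1 | intermediate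
31 | 11(13)-en-12-al (3β-OTBS, 8α-ester, 10β-OH) | C=C(C=O)[C@@H]1[C@@H]2C=C(C)[C@@H](O[Si](C)(C)C(C)(C)C)C[C@@H]2[C@@](C)(O)C[C@@H]1OC(=O)C1=CCOC(C)(C)OC1 | intermediate
32 | 11(13)-en-12-oic acid (3β-OTBS, 8α-ester, 10β-OH) | C=C(C(=O)O)[C@@H]1[C@@H]2C=C(C)[C@@H](O[Si](C)(C)C(C)(C)C)C[C@@H]2[C@@](C)(O)C[C@@H]1OC(=O)C1=CCOC(C)(C)OC1 | intermediate
33 | 3β-hydroxy acid (8α-ester, 10β-OH, acetonide) | C=C(C(=O)O)[C@@H]1[C@@H]2C=C(C)[C@@H](O)C[C@@H]2[C@@](C)(O)C[C@@H]1OC(=O)C1=CCOC(C)(C)OC1 | intermediate
34 | 3β-acetoxy acid (8α-ester, 10β-OH, acetonide) | C=C(C(=O)O)[C@@H]1[C@@H]2C=C(C)[C@@H](OC(C)=O)C[C@@H]2[C@@](C)(O)C[C@@H]1OC(=O)C1=CCOC(C)(C)OC1 | intermediate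
35 | CNP0468194.4: 3β-acetoxy-10β-hydroxy-8α-[(E)-4-hydroxy-2-(hydroxymethyl)but-2-enoyloxy] cis-fused cadina-4,11(13)-dien-12-oic acid (1S,3S,6S,7S,8S,10S in cadinane numbering) | C=C(C(=O)O)[C@@H]1[C@@H]2C=C(C)[C@@H](OC(C)=O)C[C@@H]2[C@@](C)(O)C[C@@H]1OC(=O)/C(=C/CO)CO | target

**Step count and risks**

Total step count: 23. Longest linear sequence: 18 steps (steps 1–6, 9–13, 17–23).

Three steps most likely to fail:

1. Step 12. The second ring closure may lose facial control at the aldehyde (closure through a chair with an equatorial carbonyl, or a stepwise Prins-type pathway), so that the C8 carbinol forms as an epimer mixture. The fallback sets C8 by reagent approach instead of by the cyclisation. It sets out from 19 as the C8 epimer mixture: oxidation with Dess–Martin periodinane/NaHCO3 gives the C8 ketone F1. Reduction with NaBH4/CeCl3·7H2O in MeOH at −78 °C should deliver hydride from the convex β-face, since the α-face carries C2, C5 and the C7 side chain. This returns the 8α-carbinol and comes back to the route at 19.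

2. Step 13. Capture of the C10 radical by O2 may show poor facial selectivity, or the cobalt hydride may transfer hydrogen to the ring A olefin. The fallback replaces the radical hydration by a polar Markovnikov hydration. It sets out from 19: oxymercuration with Hg(OAc)2 in THF/H2O gives the organomercurial F2, water attacking the tertiary carbon from the β-face because the axial α trajectory is closed by C5 and O-8. Demercuration with NaBH4/NaOH comes back to the route at 21.

3. Step 9. Z selectivity may erode with the α-branched phosphonate and the hindered enal, or the base may isomerise the Z enal. The fallback builds the trisubstituted olefin by iodo-olefination and carbonylation. Commercial 3-iodopropan-1-ol is silylated (TESCl, imidazole) to triethyl(3-iodopropoxy)silane F3, and PPh3 gives the phosphonium iodide F4. In one flask NaN(SiMe3)2 gives the ylide F5, I2 gives the α-iodophosphonium iodide F6, and a second equivalent of NaN(SiMe3)2 gives the α-iodo ylide F7. Stork–Zhao-type olefination of 8 with F7 should give the (Z)-vinyl iodide F8 with iodine cis to C5. Carbonylation (Pd(PPh3)4, CO, MeOH, Et3N) proceeds with retention and comes back to the route at 13.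

**Further compounds**

F1 | step 12 | C8 ketone (8-oxo analogue of 19) | CC[Si](CC)(CC)OCC[C@@H]1[C@@H]2C=C(C)[C@@H](O[Si](C)(C)C(C)(C)C)C[C@@H]2C(=C)CC1=O
F2 | step 13 | 14-(acetoxymercurio) derivative of diol 21 | CC[Si](CC)(CC)OCC[C@@H]1[C@@H]2C=C(C)[C@@H](O[Si](C)(C)C(C)(C)C)C[C@@H]2[C@@](C[Hg]OC(C)=O)(O)C[C@@H]1O
F3 | step 9 | triethyl(3-iodopropoxy)silane | CC[Si](CC)(CC)OCCCI
F4 | step 9 | triphenyl[3-(triethylsilyloxy)propyl]phosphonium iodide | CC[Si](CC)(CC)OCCC[P+](c1ccccc1)(c1ccccc1)c1ccccc1.[I-]
F5 | step 9 | triphenyl[3-(triethylsilyloxy)propylidene]phosphorane | CC[Si](CC)(CC)OCCC=P(c1ccccc1)(c1ccccc1)c1ccccc1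
F6 | step 9 | [1-iodo-3-(triethylsilyloxy)propyl]triphenylphosphonium iodide | CC[Si](CC)(CC)OCCC(I)[P+](c1ccccc1)(c1ccccc1)c1ccccc1.[I-]
F7 | step 9 | [1-iodo-3-(triethylsilyloxy)propylidene]triphenylphosphorane | CC[Si](CC)(CC)OCCC(I)=P(c1ccccc1)(c1ccccc1)c1ccccc1
F8 | step 9 | (Z)-vinyl iodide: iodo analogue of ester 13 with iodine in place of CO2Me, cis to C5 | I/C(CCO[Si](CC)(CC)CC)=C\C=C(C)/[C@@H](O[Si](C)(C)C(C)(C)C)CC=C(C)C
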